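**Plan**

1. Locants: oxane ring O1, C2 (bears the acrylic acid unit), C3, C4, C5 (bears the chain), C6; side chain C1'–C13'. Retrosynthetic cuts: CO2H back to CH2OH; C1'–C2' (α-sulfonyl carbanion plus terminal epoxide, sulfone then removed); ring bond C4–C5 (radical closure); ether bond O1–C6; in the epoxide fragment C4'–CH3 and C5'–C6'.
2. Enabling feature: O1 joins an allylic carbinol carbon (C2) to a CH2 (C6), and C5 carries its chain through a CH2 (C1'). An O1–C6 allyl ether whose C5=C1' bond bears PhSO2 on C1' therefore puts an electron-poor alkene six atoms from a C4 radical.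
3. Forward: Morita–Baylis–Hillman adduct (C2–C4 plus acrylate) → O-alkylation with a sulfonyl allyl bromide → iodide → C4–C5 ring closure → the sulfone carbanion opens a C15 epoxide (from D-glycerate and geranyl bromide) → desulfonylation → oxidation to the acid.
4. Stereochemistry: C2 from the β-isocupreidine-catalysed Morita–Baylis–Hillman reaction; C5 from the chair transition state of the cyclization (trans to C2); C3' from methyl (R)-glycerate acetonide; C4' from Felkin–Anh addition of MeTi(OiPr)3; the E alkene from geranyl bromide.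
5. Helpers: PhSO2 activates the alkene, then carries the carbanion, and leaves in step 14; the acrylate is held as the allylic alcohol from step 6 to step 15; a triethylsilyl ether masks the tertiary alcohol from step 12 to step 16.

Key step: step 7

**Route**

Step 1
Reactants: 1 allyl phenyl sulfone
Product: 3 [(1E)-3-bromoprop-1-en-1-yl]sulfonylbenzene, via 2,3-dibromopropyl phenyl sulfone 2 (not isolated)
Conditions: Br2, CH2Cl2, 0 °C; then Et3N (1.05 equiv), 0 °C
Reagents that add atoms: bromine, BrBr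
Why: Bromine addition to the allyl group followed by E1cB dehydrobromination (most acidic α-sulfonyl proton, β-bromide leaves) should give the conjugated (E)-vinyl sulfone with the primary allylic bromide intact.

Step 2
Reactants: 4 3-[(tert-butyldimethylsilyl)oxy]propanal; 5 1,1,1,3,3,3-hexafluoropropan-2-yl acrylate
Product: 7 methyl (3R)-5-[(tert-butyldimethylsilyl)oxy]-3-hydroxy-2-methylidenepentanoate, via hexafluoroisopropyl ester 6 (not isolated)
Conditions: β-isocupreidine (0.1 equiv), DMF, −55 °C; then NaOMe, MeOH, −20 to 0 °C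
Reagents that add atoms: sodium methoxide, C[O-].[Na+]
Why: Asymmetric Morita–Baylis–Hillman reaction in which the chiral quinuclidine adds to the activated acrylate and its phenolic OH organises the aldol step, so that the aliphatic aldehyde should give the (R)-carbinol (the future C2); methoxide then exchanges the activated ester.

Step 3
Reactants: 7 methyl (3R)-5-[(tert-butyldimethylsilyl)oxy]-3-hydroxy-2-methylidenepentanoate; 3 [(1E)-3-bromoprop-1-en-1-yl]sulfonylbenzene
Product: 8 methyl (3R)-5-[(tert-butyldimethylsilyl)oxy]-2-methylidene-3-{[(2E)-3-(phenylsulfonyl)prop-2-en-1-yl]oxy}pentanoate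
Conditions: Ag2O, 4 Å molecular sieves, CH2Cl2, 23 °C, dark
Reagents that add atoms: none
Why: Silver oxide-mediated Williamson etherification, in which silver activates the primary allylic bromide toward the neutral alcohol, so no free alkoxide arises that could cause retro-aldol, allylic transposition or oxa-Michael addition, and the carbinol centre is untouched.

Step 4
Reactants: 8 methyl (3R)-5-[(tert-butyldimethylsilyl)oxy]-2-methylidene-3-{[(2E)-3-(phenylsulfonyl)prop-2-en-1-yl]oxy}pentanoate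
Product: 9 methyl (3R)-5-hydroxy-2-methylidene-3-{[(2E)-3-(phenylsulfonyl)prop-2-en-1-yl]oxy}pentanoate
Conditions: camphorsulfonic acid (0.1 equiv), MeOH, 0 °C
Reagents that add atoms: none
Why: Acid-catalysed methanolysis of the primary silyl ether, chosen over fluoride so that no alkoxide can add to the acrylate or the vinyl sulfone.

Step 5
Reactants: 9 methyl (3R)-5-hydroxy-2-methylidene-3-{[(2E)-3-(phenylsulfonyl)prop-2-en-1-yl]oxy}pentanoate
Product: 10 methyl (3R)-5-iodo-2-methylidene-3-{[(2E)-3-(phenylsulfonyl)prop-2-en-1-yl]oxy}pentanoate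
Conditions: I2, PPh3, imidazole, CH2Cl2, 0 °C
Reagents that add atoms: iodine, II
Why: Appel-type iodination of the unhindered primary alcohol through its alkoxyphosphonium salt, with the phosphine consumed by iodine before the alcohol is added.

Step 6
Reactants: 10 methyl (3R)-5-iodo-2-methylidene-3-{[(2E)-3-(phenylsulfonyl)prop-2-en-1-yl]oxy}pentanoate
Product: 11 (3R)-5-iodo-2-methylidene-3-{[(2E)-3-(phenylsulfonyl)prop-2-en-1-yl]oxy}pentan-1-ol
Conditions: i-Bu2AlH (2.5 equiv), CH2Cl2, −78 °C; Rochelle salt work-up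
Reagents that add atoms: none
Why: 1,2-Reduction of the α-substituted acrylate to the allylic alcohol at −78 °C, where iodide and vinyl sulfone should be inert; this removes the second radical and Michael acceptor before the ring closure and the carbanion step.

Step 7
Reactants: 11 (3R)-5-iodo-2-methylidene-3-{[(2E)-3-(phenylsulfonyl)prop-2-en-1-yl]oxy}pentan-1-ol
Product: 12 2-{(2R,5S)-5-[(phenylsulfonyl)methyl]oxan-2-yl}prop-2-en-1-ol
Conditions: (Me3Si)3SiH (1.5 equiv, slow addition), Et3B (0.3 equiv), air, toluene, 0.01 M, 0 to 23 °C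
Reagents that add atoms: none
Why: The silyl radical abstracts iodine from C4 of 11, the primary C4 radical adds to C5 (the β-carbon of the vinyl sulfone), and the sulfonyl-stabilised C1' radical takes hydrogen from (Me3Si)3SiH and carries the chain. The closest known reaction type is the reductive radical cyclization of ω-iodoalkyl allyl ethers onto acceptor alkenes (intramolecular Giese addition by the silane or tin hydride method). The oxane ring (C4, C3, C2, O1, C6, C5) closes in the 6-exo-trig mode. The new stereocentre C5 is controlled by the existing C2 centre through a chair-like transition state with the C2 substituent and the C5=C1' vinyl sulfone both pseudo-equatorial, which should give the 2,5-trans ring. The step needs 6-exo addition to beat 7-endo attack, 1,5-hydrogen transfer from C6 or from the allylic CH2OH, and direct reduction; the polarity match of nucleophilic radical and electron-poor β-carbon, the slow hydrogen donor and high dilution secure this. The 1,1-disubstituted alkene on C2 is unactivated and reachable only by disfavoured 4-exo or 5-endo closure, so it should stay out of the reaction.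

Step 8
Reactants: 13 methyl (4R)-2,2-dimethyl-1,3-dioxolane-4-carboxylate
Product: 15 1-[(4R)-2,2-dimethyl-1,3-dioxolan-4-yl]ethan-1-one, via Weinreb amide 14 (not isolated)
Conditions: MeNH(OMe)·HCl, i-PrMgCl (3 equiv), THF, −20 °C; then MeMgBr, 0 °C
Reagents that add atoms: N,O-dimethylhydroxylamine hydrochloride, CNOC.Cl (its MeN(OMe) group is found in 14 only); methylmagnesium bromide, C[Mg]Br
Why: The magnesium amide converts the ester into the Weinreb amide, whose chelated tetrahedral adduct with MeMgBr collapses only on work-up, so the methyl ketone should form without over-addition and without loss of the α-stereocentre.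

Step 9
Reactants: 15 1-[(4R)-2,2-dimethyl-1,3-dioxolan-4-yl]ethan-1-one; 16 geranyl bromide, (2E)-1-bromo-3,7-dimethylocta-2,6-diene
Product: 17 (4E)-1-[(4R)-2,2-dimethyl-1,3-dioxolan-4-yl]-5,9-dimethyldeca-4,8-dien-1-one
Conditions: LiN(i-Pr)2, THF, −78 °C; then 16, DMPU, −78 to −30 °C
Reagents that add atoms: none
Why: Kinetic deprotonation at the unhindered methyl group and SN2 alkylation of the lithium enolate by the allylic bromide forms C5'–C6' and brings in both alkenes, while the dioxolane α-hydrogen is left alone at low temperature.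

Step 10
Reactants: 17 (4E)-1-[(4R)-2,2-dimethyl-1,3-dioxolan-4-yl]-5,9-dimethyldeca-4,8-dien-1-one
Product: 18 (2R,5E)-2-[(4R)-2,2-dimethyl-1,3-dioxolan-4-yl]-6,10-dimethylundeca-5,9-dien-2-ol
Conditions: MeTi(OiPr)3 (3 equiv), THF, −40 to 0 °C
Reagents that add atoms: methyltitanium triisopropoxide, C[Ti](OC(C)C)(OC(C)C)OC(C)C
Why: The alkoxytitanium reagent cannot chelate, so the addition should follow the polar Felkin–Anh model (methyl enters anti to the dioxolane C–O bond, past the ring hydrogen), which sets the tertiary carbinol (the future C4') as (R).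

Step 11
Reactants: 18 (2R,5E)-2-[(4R)-2,2-dimethyl-1,3-dioxolan-4-yl]-6,10-dimethylundeca-5,9-dien-2-ol
Product: 19 (2R,3R,6E)-3,7,11-trimethyldodeca-6,10-diene-1,2,3-triol
Conditions: AcOH–H2O (4:1), 40 °C
Reagents that add atoms: none
Why: Mild acid hydrolysis of the terminal acetonide; the trisubstituted alkenes and the tertiary alcohol should tolerate aqueous acetic acid.

Step 12
Reactants: 19 (2R,3R,6E)-3,7,11-trimethyldodeca-6,10-diene-1,2,3-triol
Product: 22 triethyl{[(2R,5E)-6,10-dimethyl-2-[(2R)-oxiran-2-yl]undeca-5,9-dien-2-yl]oxy}silane, via primary tosylate 20 (not isolated), via epoxy alcohol 21 (not isolated)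
Conditions: NaH (3.3 equiv), 1-(4-methylbenzenesulfonyl)imidazole (1.05 equiv), THF, 0 to 23 °C; then Et3SiCl, 0 °C
Reagents that add atoms: 1-(4-methylbenzenesulfonyl)imidazole, Cc1ccc(cc1)S(=O)(=O)n1ccnc1 (its sulfonyl group is found in 20 only); chlorotriethylsilane, CC[Si](Cl)(CC)CC
Why: Selective sulfonylation of the primary alkoxide and intramolecular Williamson displacement by the neighbouring secondary alkoxide (only the C1–O bond is made and broken, so C2 keeps its configuration) should give the terminal epoxide, and the remaining tertiary alkoxide is silylated in the same flask.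

Step 13
Reactants: 12 2-{(2R,5S)-5-[(phenylsulfonyl)methyl]oxan-2-yl}prop-2-en-1-ol; 22 triethyl{[(2R,5E)-6,10-dimethyl-2-[(2R)-oxiran-2-yl]undeca-5,9-dien-2-yl]oxy}silane
Product: 23 2-{(2R,5S)-5-[(3R,4R,7E)-3-hydroxy-4,8,12-trimethyl-1-(phenylsulfonyl)-4-[(triethylsilyl)oxy]trideca-7,11-dien-1-yl]oxan-2-yl}prop-2-en-1-ol (both C1' epimers)
Conditions: n-BuLi (2.1 equiv), THF, −78 °C; then 22, BF3·OEt2 (2.5 equiv), −78 °C
Reagents that add atoms: none
Why: Lewis acid-promoted opening of a terminal epoxide by a lithiated sulfone: the α-sulfonyl carbanion of the dianion of 12 attacks the CH2 terminus (SN2, no stereocentre of 22 is touched) and forms C1'–C2'; the new sulfonyl-bearing centre is of no consequence.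

Step 14
Reactants: 23 2-{(2R,5S)-5-[(3R,4R,7E)-3-hydroxy-4,8,12-trimethyl-1-(phenylsulfonyl)-4-[(triethylsilyl)oxy]trideca-7,11-dien-1-yl]oxan-2-yl}prop-2-en-1-ol
Product: 24 2-{(2R,5S)-5-[(3R,4R,7E)-3-hydroxy-4,8,12-trimethyl-4-[(triethylsilyl)oxy]trideca-7,11-dien-1-yl]oxan-2-yl}prop-2-en-1-ol
Conditions: Na(Hg) (6%), Na2HPO4, MeOH–THF, −20 to 0 °C
Reagents that add atoms: none
Why: Reductive desulfonylation by electron transfer from sodium amalgam cleaves the alkyl C–S bond; the hydroxyl is γ and not β to the sulfone, so no elimination should occur, and the isolated alkenes are inert.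

Step 15
Reactants: 24 2-{(2R,5S)-5-[(3R,4R,7E)-3-hydroxy-4,8,12-trimethyl-4-[(triethylsilyl)oxy]trideca-7,11-dien-1-yl]oxan-2-yl}prop-2-en-1-ol
Product: 25 2-{(2R,5S)-5-[(3R,4R,7E)-3-hydroxy-4,8,12-trimethyl-4-[(triethylsilyl)oxy]trideca-7,11-dien-1-yl]oxan-2-yl}prop-2-enal
Conditions: MnO2 (activated, excess), CH2Cl2, 23 °C
Reagents that add atoms: none
Why: MnO2 oxidises only the allylic primary alcohol to the 2-substituted acrolein; the secondary alcohol is not allylic and the tertiary oxygen is silylated, so no glycol cleavage can intervene.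

Step 16
Reactants: 25 2-{(2R,5S)-5-[(3R,4R,7E)-3-hydroxy-4,8,12-trimethyl-4-[(triethylsilyl)oxy]trideca-7,11-dien-1-yl]oxan-2-yl}prop-2-enal
Product: 27 2-{(2R,5S)-5-[(3R,4R,7E)-3,4-dihydroxy-4,8,12-trimethyltrideca-7,11-dien-1-yl]oxan-2-yl}prop-2-enoic acid, via triethylsilyl ether acid 26 (not isolated)
Conditions: NaClO2, NaH2PO4, 2-methylbut-2-ene, t-BuOH–H2O, 0 to 23 °C; then 1 M HCl, THF, 23 °C
Reagents that add atoms: sodium chlorite, [Na+].[O-]Cl=O
Why: Pinnick oxidation turns the enal into the acrylic acid while 2-methylbut-2-ene scavenges HOCl and so protects the trisubstituted alkenes; dilute acid then hydrolyses the tertiary triethylsilyl ether.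

**Compound list**

1 | allyl phenyl sulfone | C=CCS(=O)(=O)c1ccccc1 | starting material
2 | 2,3-dibromopropyl phenyl sulfone (racemic) | BrCC(Br)CS(=O)(=O)c1ccccc1 | intermediate
3 | [(1E)-3-bromoprop-1-en-1-yl]sulfonylbenzene | BrC/C=C/S(=O)(=O)c1ccccc1 | intermediate
4 | 3-[(tert-butyldimethylsilyl)oxy]propanal | O=CCCO[Si](C)(C)C(C)(C)C | starting material
5 | 1,1,1,3,3,3-hexafluoropropan-2-yl acrylate | C=CC(=O)OC(C(F)(F)F)C(F)(F)F | starting material
6 | 1,1,1,3,3,3-hexafluoropropan-2-yl (3R)-5-[(tert-butyldimethylsilyl)oxy]-3-hydroxy-2-methylidenepentanoate | C=C(C(=O)OC(C(F)(F)F)C(F)(F)F)[C@H](O)CCO[Si](C)(C)C(C)(C)C | intermediate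
7 | methyl (3R)-5-[(tert-butyldimethylsilyl)oxy]-3-hydroxy-2-methylidenepentanoate | C=C(C(=O)OC)[C@H](O)CCO[Si](C)(C)C(C)(C)C | intermediate
8 | methyl (3R)-5-[(tert-butyldimethylsilyl)oxy]-2-methylidene-3-{[(2E)-3-(phenylsulfonyl)prop-2-en-1-yl]oxy}pentanoate | C=C(C(=O)OC)[C@H](OC/C=C/S(=O)(=O)c1ccccc1)CCO[Si](C)(C)C(C)(C)C | intermediate
9 | methyl (3R)-5-hydroxy-2-methylidene-3-{[(2E)-3-(phenylsulfonyl)prop-2-en-1-yl]oxy}pentanoate | C=C(C(=O)OC)[C@H](OC/C=C/S(=O)(=O)c1ccccc1)CCO | intermediate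
10 | methyl (3R)-5-iodo-2-methylidene-3-{[(2E)-3-(phenylsulfonyl)prop-2-en-1-yl]oxy}pentanoate | C=C(C(=O)OC)[C@H](OC/C=C/S(=O)(=O)c1ccccc1)CCI | intermediate
11 | (3R)-5-iodo-2-methylidene-3-{[(2E)-3-(phenylsulfonyl)prop-2-en-1-yl]oxy}pentan-1-ol | C=C(CO)[C@H](OC/C=C/S(=O)(=O)c1ccccc1)CCI | intermediate
12 | 2-{(2R,5S)-5-[(phenylsulfonyl)methyl]oxan-2-yl}prop-2-en-1-ol (2,5-trans) | C=C(CO)[C@H]1CC[C@H](CS(=O)(=O)c2ccccc2)CO1 | intermediate
13 | methyl (4R)-2,2-dimethyl-1,3-dioxolane-4-carboxylate | CC1(C)OC[C@@H](O1)C(=O)OC | starting material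
14 | (4R)-N-methoxy-N,2,2-trimethyl-1,3-dioxolane-4-carboxamide | CC1(C)OC[C@@H](O1)C(=O)N(C)OC | intermediate
15 | 1-[(4R)-2,2-dimethyl-1,3-dioxolan-4-yl]ethan-1-one | CC1(C)OC[C@@H](O1)C(C)=O | intermediate
16 | geranyl bromide, (2E)-1-bromo-3,7-dimethylocta-2,6-diene | BrC/C=C(\C)CCC=C(C)C | starting material
17 | (4E)-1-[(4R)-2,2-dimethyl-1,3-dioxolan-4-yl]-5,9-dimethyldeca-4,8-dien-1-one | CC1(C)OC[C@@H](O1)C(=O)CC/C=C(\C)CCC=C(C)C | intermediate
18 | (2R,5E)-2-[(4R)-2,2-dimethyl-1,3-dioxolan-4-yl]-6,10-dimethylundeca-5,9-dien-2-ol | CC1(C)OC[C@@H](O1)[C@](C)(O)CC/C=C(\C)CCC=C(C)C | intermediate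
19 | (2R,3R,6E)-3,7,11-trimethyldodeca-6,10-diene-1,2,3-triol | OC[C@@H](O)[C@](C)(O)CC/C=C(\C)CCC=C(C)C | intermediate
20 | (2R,3R,6E)-2,3-dihydroxy-3,7,11-trimethyldodeca-6,10-dien-1-yl 4-methylbenzenesulfonate | Cc1ccc(cc1)S(=O)(=O)OC[C@@H](O)[C@](C)(O)CC/C=C(\C)CCC=C(C)C | intermediate
21 | (2R,5E)-6,10-dimethyl-2-[(2R)-oxiran-2-yl]undeca-5,9-dien-2-ol | C1[C@@H](O1)[C@](C)(O)CC/C=C(\C)CCC=C(C)C | intermediate
22 | triethyl{[(2R,5E)-6,10-dimethyl-2-[(2R)-oxiran-2-yl]undeca-5,9-dien-2-yl]oxy}silane | C1[C@@H](O1)[C@](C)(O[Si](CC)(CC)CC)CC/C=C(\C)CCC=C(C)C | intermediate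
23 | 2-{(2R,5S)-5-[(3R,4R,7E)-3-hydroxy-4,8,12-trimethyl-1-(phenylsulfonyl)-4-[(triethylsilyl)oxy]trideca-7,11-dien-1-yl]oxan-2-yl}prop-2-en-1-ol (both C1' epimers) | C=C(CO)[C@H]1CC[C@H](C(C[C@@H](O)[C@](C)(O[Si](CC)(CC)CC)CC/C=C(\C)CCC=C(C)C)S(=O)(=O)c2ccccc2)CO1 | intermediate
24 | 2-{(2R,5S)-5-[(3R,4R,7E)-3-hydroxy-4,8,12-trimethyl-4-[(triethylsilyl)oxy]trideca-7,11-dien-1-yl]oxan-2-yl}prop-2-en-1-ol | C=C(CO)[C@H]1CC[C@H](CC[C@@H](O)[C@](C)(O[Si](CC)(CC)CC)CC/C=C(\C)CCC=C(C)C)CO1 | intermediate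
25 | 2-{(2R,5S)-5-[(3R,4R,7E)-3-hydroxy-4,8,12-trimethyl-4-[(triethylsilyl)oxy]trideca-7,11-dien-1-yl]oxan-2-yl}prop-2-enal | C=C(C=O)[C@H]1CC[C@H](CC[C@@H](O)[C@](C)(O[Si](CC)(CC)CC)CC/C=C(\C)CCC=C(C)C)CO1 | intermediate
26 | 2-{(2R,5S)-5-[(3R,4R,7E)-3-hydroxy-4,8,12-trimethyl-4-[(triethylsilyl)oxy]trideca-7,11-dien-1-yl]oxan-2-yl}prop-2-enoic acid | C=C(C(=O)O)[C@H]1CC[C@H](CC[C@@H](O)[C@](C)(O[Si](CC)(CC)CC)CC/C=C(\C)CCC=C(C)C)CO1 | intermediate
27 | 2-{(2R,5S)-5-[(3R,4R,7E)-3,4-dihydroxy-4,8,12-trimethyltrideca-7,11-dien-1-yl]oxan-2-yl}prop-2-enoic acid | C=C(C(=O)O)[C@H]1CC[C@H](CC[C@@H](O)[C@](C)(O)CC/C=C(\C)CCC=C(C)C)CO1 | target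

**Totals and risks**

Total step count: 16. Longest linear sequence: 10 steps (steps 2 to 7 and 13 to 16, from 4).

Step 7 (most at risk). The two faces of the C5=C1' alkene may not be told apart well enough, so that the cis ring forms alongside the trans ring. The C4 radical may also be lost by 1,5-hydrogen transfer or by direct reduction before it cyclizes. The fallback closes the same bond as a closed-shell anion at low temperature, where no hydrogen-atom transfer or hydride reduction exists. It sets out from 11. Silylation (t-BuMe2SiCl, imidazole, CH2Cl2) should give tert-butyl{[(3R)-5-iodo-2-methylidene-3-{[(2E)-3-(phenylsulfonyl)prop-2-en-1-yl]oxy}pentyl]oxy}dimethylsilane F1. Iodine–lithium exchange (t-BuLi, 2.1 equiv, pentane–Et2O, −100 °C) should then give the primary alkyllithium, which adds 6-exo to the vinyl sulfone on warming to −78 °C through a lithium-bridged chair. A methanol quench should give tert-butyldimethyl({2-[(2R,5S)-5-[(phenylsulfonyl)methyl]oxan-2-yl]prop-2-en-1-yl}oxy)silane F2. Bu4NF in THF removes the silyl group, and the route is rejoined at 12.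

Step 10. Chelation by the dioxolane oxygen may compete with the Felkin–Anh pathway, so that methyl adds to the wrong carbonyl face or with low selectivity. The fallback sets the tertiary centre by hydroxyl-directed epoxidation instead and sets out from 17. Wittig methylenation (Ph3P=CH2 from Ph3PCH3Br and KN(SiMe3)2, THF, −78 to 0 °C) should give (4S)-4-[(5E)-6,10-dimethylundeca-1,5,9-trien-2-yl]-2,2-dimethyl-1,3-dioxolane F3. Hydrolysis (AcOH–H2O) should give (2S,6E)-7,11-dimethyl-3-methylidenedodeca-6,10-diene-1,2-diol F4. Epoxidation with VO(acac)2 (cat.) and t-BuOOH in CH2Cl2 at 0 °C is directed by the allylic hydroxyl; allylic 1,2-strain from the methylidene substituent fixes the face, and the chain alkenes are not directed. It should give the erythro epoxide (1R)-1-{(2S)-2-[(3E)-4,8-dimethylnona-3,7-dien-1-yl]oxiran-2-yl}ethane-1,2-diol F5. LiAlH4 in THF at 0 °C opens the epoxide at its CH2 terminus, and the route is rejoined at 19.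

Step 3. Alkylation of the hindered, hydrogen-bonded carbinol may be slow, so that allylic transposition of the Morita–Baylis–Hillman system or oxa-Michael addition to the vinyl sulfone takes over. The fallback forms the same ether by reductive etherification through an oxocarbenium ion and sets out from 7 and 3. Silylation of 7 (Me3SiCl, Et3N, CH2Cl2) should give methyl (3R)-5-[(tert-butyldimethylsilyl)oxy]-2-methylidene-3-[(trimethylsilyl)oxy]pentanoate F6. Oxidation of 3 with N-methylmorpholine N-oxide in MeCN should give (2E)-3-(phenylsulfonyl)prop-2-enal F7. The two are combined with Et3SiH and catalytic Me3SiOTf in CH2Cl2 at −78 °C, and the route is rejoined at 8.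

**Further compounds**

F1 | step 7 | tert-butyl{[(3R)-5-iodo-2-methylidene-3-{[(2E)-3-(phenylsulfonyl)prop-2-en-1-yl]oxy}pentyl]oxy}dimethylsilane | C=C(CO[Si](C)(C)C(C)(C)C)[C@H](OC/C=C/S(=O)(=O)c1ccccc1)CCI
F2 | step 7 | tert-butyldimethyl({2-[(2R,5S)-5-[(phenylsulfonyl)methyl]oxan-2-yl]prop-2-en-1-yl}oxy)silane | C=C(CO[Si](C)(C)C(C)(C)C)[C@H]1CC[C@H](CS(=O)(=O)c2ccccc2)CO1
F3 | step 10 | (4S)-4-[(5E)-6,10-dimethylundeca-1,5,9-trien-2-yl]-2,2-dimethyl-1,3-dioxolane | CC1(C)OC[C@@H](O1)C(=C)CC/C=C(\C)CCC=C(C)C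
F4 | step 10 | (2S,6E)-7,11-dimethyl-3-methylidenedodeca-6,10-diene-1,2-diol | OC[C@@H](O)C(=C)CC/C=C(\C)CCC=C(C)C
F5 | step 10 | (1R)-1-{(2S)-2-[(3E)-4,8-dimethylnona-3,7-dien-1-yl]oxiran-2-yl}ethane-1,2-diol | OC[C@@H](O)[C@@]1(CO1)CC/C=C(\C)CCC=C(C)C
F6 | step 3 | methyl (3R)-5-[(tert-butyldimethylsilyl)oxy]-2-methylidene-3-[(trimethylsilyl)oxy]pentanoate | C=C(C(=O)OC)[C@H](O[Si](C)(C)C)CCO[Si](C)(C)C(C)(C)C
F7 | step 3 | (2E)-3-(phenylsulfonyl)prop-2-enal | O=C/C=C/S(=O)(=O)c1ccccc1
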